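A direct plan would make the flavone first, protect it as 5,7-bis(benzyloxy)-3-methoxyflavone (A1), put a one-carbon handle on C8 via an iodide and then grow ring D on it: coupling to a benzyl alkynyl ether (A2), dichloroketene cycloaddition and dechlorination to a cyclobutenone (A3), benzannulation with 1-methoxypropyne to phenol A4, acylation to ester A5, Fries rearrangement, debenzylation.
Its weakest steps would be three. (1) The six operations from A1 to A3 would only hang a four-membered ring on C8, and would pass through A2, an ynol ether that rearranges near room temperature. (2) The benzannulation A3 → A4 would have to build ring D with one ketene–alkyne regiochemistry on the most advanced material. (3) The TiCl4 Fries rearrangement of A5 would free benzyl cations beside two phloroglucinol rings one step before the end.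

**Plan of the new route**
Rings: A = benzo ring of the chromone, C = pyrone, D = hexasubstituted ring of the dihydrochalcone. The retrosynthesis cuts ring C first (O1–C2, with the C2–C3 bond traced back to a benzoate on the future O1), then the CH2–ring D bond, then the CH2–C8 bond. Rings D and A are bought as phloroglucinols and joined through the methylene; ring C is closed last.
Enabling feature: the C8 methylene lies between the oxygen-bearing C7 and C8a and para to C5–O. Before ring C exists it is therefore a 2,4-dialkoxybenzyl carbon that ionises readily, while ring D has a single unsubstituted carbon, ortho and para to its free hydroxyls.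
The oxygen that becomes O1 directs the one-carbon unit, carries the benzoyl group through the union, hands it only to ring A's ketone, and then closes ring C, so the bridge can end only on C8. Ring D is never built and carries its phenylpropanoyl group from the first step, so no cyclobutenone run-up, no benzannulation and no Fries step arises.

Key step: step 6

Assumption: both phloroglucinol starting materials are taken as purchasable; in open-chain ring-A intermediates the acyl-bearing carbon is C1, so C2–O is the future O1 and C3 the future C8.

Step 1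
Reactants: 1 2-methylbenzene-1,3,5-triol; 2 3-phenylpropanoyl chloride
Product: 3 1-(2,4,6-trihydroxy-3-methylphenyl)-3-phenylpropan-1-one
Conditions: AlCl3 (3.5 equiv), PhNO2–CH2Cl2, 0 → 45 °C; aq. HCl
Reagents that add atoms: none
Why: Friedel–Crafts C-acylation of a phloroglucinol, in which the two unsubstituted ring carbons of 1 are equivalent so that only one ketone can form, and chelation of the product to aluminium should hold back a second acylation.

Step 2
Reactants: 3 1-(2,4,6-trihydroxy-3-methylphenyl)-3-phenylpropan-1-one
Product: 4 1-(2,6-dihydroxy-4-methoxy-3-methylphenyl)-3-phenylpropan-1-one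
Conditions: Me2SO4 (1.05 equiv), K2CO3 (1.1 equiv), acetone, rt → 40 °C
Reagents that add atoms: dimethyl sulfate, COS(=O)(=O)OC
Why: Selective mono-O-methylation of a 2,4,6-trihydroxyaryl ketone (Williamson type), expected at the 4-hydroxyl because it is para to the carbonyl, the most acidic and not flanked by the acyl group, while the two ortho hydroxyls alternate in the hydrogen bond to the ketone; the ring carbon left free in 4 is the only unsubstituted carbon of ring D.

Step 3
Reactants: 5 2-methoxy-1-(2,4,6-trihydroxyphenyl)ethan-1-one
Product: 6 1-[2,4-bis(benzyloxy)-6-hydroxyphenyl]-2-methoxyethan-1-one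
Conditions: BnBr (2.05 equiv), K2CO3 (2.2 equiv), DMF, rt
Reagents that add atoms: benzyl bromide, BrCc1ccccc1
Why: Williamson etherification limited to two equivalents, in which the hydroxyl chelated to the ketone is alkylated last, so that the single phenol left free in 6 is the one ortho to the acyl group (the future O1).

Step 4
Reactants: 6 1-[2,4-bis(benzyloxy)-6-hydroxyphenyl]-2-methoxyethan-1-one
Product: 7 1-{4,6-bis(benzyloxy)-3-[(dimethylamino)methyl]-2-hydroxyphenyl}-2-methoxyethan-1-one
Conditions: CH2(NMe2)2 (2 equiv), 1,4-dioxane, 90 °C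
Reagents that add atoms: N,N,N',N'-tetramethylmethanediamine, CN(C)CN(C)C
Why: Phenolic Mannich reaction with an aminal, in which the acidic phenol protonates the aminal and the iminium ion is delivered within the phenoxide ion pair to the only free ortho carbon, C3 (the future C8), while C5 is para to the phenol and flanked by two benzyloxy groups and the ketone α-carbon is not enolised without acid.

Step 5
Reactants: 7 1-{4,6-bis(benzyloxy)-3-[(dimethylamino)methyl]-2-hydroxyphenyl}-2-methoxyethan-1-one
Product: 8 [2-(benzoyloxy)-4,6-bis(benzyloxy)-3-(methoxyacetyl)phenyl]methyl benzoate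
Conditions: Bz2O (3 equiv), DMAP (0.1 equiv), xylene, 130 °C
Reagents that add atoms: benzoic anhydride, O=C(OC(=O)c1ccccc1)c1ccccc1
Why: Anhydride cleavage of a phenolic Mannich base, the reaction type by which acetic anhydride turns such bases into acetoxybenzyl acetates: the phenol is O-benzoylated, the amine N-benzoylated, and benzoate displaces the acylammonium group from the electron-rich benzylic carbon, which places the benzoyl group later needed for ring C on the future O1 and a leaving group on the bridge carbon in one operation.

Step 6
Reactants: 8 [2-(benzoyloxy)-4,6-bis(benzyloxy)-3-(methoxyacetyl)phenyl]methyl benzoate; 4 1-(2,6-dihydroxy-4-methoxy-3-methylphenyl)-3-phenylpropan-1-one (1.3 equiv)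
Product: 9 3,5-bis(benzyloxy)-2-{[2,4-dihydroxy-6-methoxy-5-methyl-3-(3-phenylpropanoyl)phenyl]methyl}-6-(methoxyacetyl)phenyl benzoate
Conditions: Sc(OSO2CF3)3 (10 mol %), CH2Cl2–(CF3)2CHOH, 0 °C → rt
Reagents that add atoms: none
Why: The scandium salt should ionise the benzylic benzoate of 8 to a benzyl cation stabilised by the ortho- and para-benzyloxy groups on C4 and C6 of ring A and, by neighbouring-group participation, by the aryl benzoate on C2; ring D of 4 attacks it with its only unsubstituted carbon, which is ortho to one free hydroxyl, para to the other and ortho to the methoxy group, and loss of a proton restores the arene. The closest known reaction type is the acid-catalysed Friedel–Crafts C-benzylation of acylphloroglucinols and flavonoid A rings by electron-rich benzylic alcohols or esters. No ring is closed and no stereocentre is formed. The step needs C- rather than O-alkylation and attack by ring D rather than by ring A of a second molecule: ring D has two free phenols and is the stronger π-nucleophile, whereas the only free carbon of ring A (C5) lies between two benzyloxy groups on a ring without a free phenol. The site on ring A is not a matter of selectivity, because the electrophilic carbon already sits on C3 beside the oxygen that will become O1. The aryl benzoate, the benzyl ethers and both ketones should survive a catalytic oxophilic Lewis acid at room temperature, so the benzoyl group for ring C arrives in 9 on the right oxygen.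

Step 7
Reactants: 9 3,5-bis(benzyloxy)-2-{[2,4-dihydroxy-6-methoxy-5-methyl-3-(3-phenylpropanoyl)phenyl]methyl}-6-(methoxyacetyl)phenyl benzoate
Product: 11 5,7-bis(benzyloxy)-8-{[2,4-dihydroxy-6-methoxy-5-methyl-3-(3-phenylpropanoyl)phenyl]methyl}-3-methoxyflavone, via 1,3-diketone 10 (not isolated)
Conditions: LiN(SiMe3)2 (4.5 equiv), THF, −78 → −10 °C; AcOH; then TsOH·H2O (0.2 equiv), toluene, 70 °C
Reagents that add atoms: none
Why: Baker–Venkataraman rearrangement and cyclodehydration: the enolate of ring A's methoxyacetyl group takes the benzoyl group from the neighbouring ester through a six-membered transition state, a path closed to ring D's ketone, which has no ortho ester and whose phenols are only deprotonated, and in 10 the sole free hydroxyl ortho to the diketone is the one beside the methylene (the other ortho oxygen is benzylated), so acid can close ring C only with the bridge on C8; the stereocentre of racemic 10 is erased on dehydration.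

Step 8
Reactants: 11 5,7-bis(benzyloxy)-8-{[2,4-dihydroxy-6-methoxy-5-methyl-3-(3-phenylpropanoyl)phenyl]methyl}-3-methoxyflavone
Product: 12 8-{[2,4-dihydroxy-6-methoxy-5-methyl-3-(3-phenylpropanoyl)phenyl]methyl}-5,7-dihydroxy-3-methoxyflavone (CNP0280022.0)
Conditions: H2 (1 atm), 10% Pd/C, EtOAc–MeOH, rt
Reagents that add atoms: none
Why: Catalytic hydrogenolysis of the two aryl benzyl ethers under neutral conditions, which should spare the chelated aryl ketone, the tetrasubstituted C2=C3 enol ether, the methyl ethers and the diarylmethane, and avoids the alkali in which methylene-bridged phloroglucinols exchange their halves.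

**Compound list**
1 | 2-methylbenzene-1,3,5-triol | Cc1c(O)cc(O)cc1O | starting material
2 | 3-phenylpropanoyl chloride | O=C(Cl)CCc1ccccc1 | starting material
3 | 1-(2,4,6-trihydroxy-3-methylphenyl)-3-phenylpropan-1-one | Cc1c(O)cc(O)c(C(=O)CCc2ccccc2)c1O | intermediate
4 | 1-(2,6-dihydroxy-4-methoxy-3-methylphenyl)-3-phenylpropan-1-one | COc1cc(O)c(C(=O)CCc2ccccc2)c(O)c1C | intermediate
5 | 2-methoxy-1-(2,4,6-trihydroxyphenyl)ethan-1-one | COCC(=O)c1c(O)cc(O)cc1O | starting material
6 | 1-[2,4-bis(benzyloxy)-6-hydroxyphenyl]-2-methoxyethan-1-one | COCC(=O)c1c(O)cc(OCc2ccccc2)cc1OCc1ccccc1 | intermediate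
7 | 1-{4,6-bis(benzyloxy)-3-[(dimethylamino)methyl]-2-hydroxyphenyl}-2-methoxyethan-1-one | COCC(=O)c1c(O)c(CN(C)C)c(OCc2ccccc2)cc1OCc1ccccc1 | intermediate
8 | [2-(benzoyloxy)-4,6-bis(benzyloxy)-3-(methoxyacetyl)phenyl]methyl benzoate | COCC(=O)c1c(OC(=O)c2ccccc2)c(COC(=O)c2ccccc2)c(OCc2ccccc2)cc1OCc1ccccc1 | intermediate (precursor of the key step)
9 | 3,5-bis(benzyloxy)-2-{[2,4-dihydroxy-6-methoxy-5-methyl-3-(3-phenylpropanoyl)phenyl]methyl}-6-(methoxyacetyl)phenyl benzoate | COCC(=O)c1c(OC(=O)c2ccccc2)c(Cc2c(O)c(C(=O)CCc3ccccc3)c(O)c(C)c2OC)c(OCc2ccccc2)cc1OCc1ccccc1 | intermediate (product of the key step)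
10 | 1-[4,6-bis(benzyloxy)-3-{[2,4-dihydroxy-6-methoxy-5-methyl-3-(3-phenylpropanoyl)phenyl]methyl}-2-hydroxyphenyl]-2-methoxy-3-phenylpropane-1,3-dione (racemic) | COC(C(=O)c1ccccc1)C(=O)c1c(O)c(Cc2c(O)c(C(=O)CCc3ccccc3)c(O)c(C)c2OC)c(OCc2ccccc2)cc1OCc1ccccc1 | intermediate (not isolated)
11 | 5,7-bis(benzyloxy)-8-{[2,4-dihydroxy-6-methoxy-5-methyl-3-(3-phenylpropanoyl)phenyl]methyl}-3-methoxyflavone | COc1c(C)c(O)c(C(=O)CCc2ccccc2)c(O)c1Cc1c(OCc2ccccc2)cc(OCc2ccccc2)c2c(=O)c(OC)c(-c3ccccc3)oc12 | intermediate
12 | 8-{[2,4-dihydroxy-6-methoxy-5-methyl-3-(3-phenylpropanoyl)phenyl]methyl}-5,7-dihydroxy-3-methoxyflavone (CNP0280022.0) | COc1c(C)c(O)c(C(=O)CCc2ccccc2)c(O)c1Cc1c(O)cc(O)c2c(=O)c(OC)c(-c3ccccc3)oc12 | target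

**Count and risks**
Total step count: 8. Longest linear sequence: 6 steps (steps 3 to 8). The target has no stereocentre.

Steps most likely to fail:

1. Step 6. The benzyl cation may be consumed by ring A of a second molecule (self-alkylation at C5, oligomers), ring D may be alkylated on oxygen, or benzyl ethers may be lost to the Lewis acid. Fallback, an acid-free quinone methide union: it sets out from 7, which is heated with 4 in 1,4-dioxane at 100 °C. Loss of dimethylamine gives the ortho-quinone methide across C2(O)–C3(=CH2) of ring A, and the free carbon of ring D captures it to give 1-[4,6-bis(benzyloxy)-3-{[2,4-dihydroxy-6-methoxy-5-methyl-3-(3-phenylpropanoyl)phenyl]methyl}-2-hydroxyphenyl]-2-methoxyethan-1-one F1. The polyanion of F1 (LiN(SiMe3)2, THF, −78 °C) is then C-benzoylated with one equivalent of benzoyl chloride. This should occur at the methoxyacetyl enolate, the more acidic of the two ketone enolates because ring D's ketone carries two ortho phenoxides. The product is 10, where the route is rejoined before the acid cyclisation of step 7. This path is the fallback because its selectivity rests on enolate acidity and not on intramolecular delivery.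

2. Step 5. The amine may leave before the phenol is acylated, so that the quinone methide dimerises, or the cleavage may stop at the aryl benzoate. Fallback, a nitrogen-free formyl route: it sets out from 6. Magnesium-templated ortho-formylation (MgCl2, Et3N, paraformaldehyde, MeCN, reflux) should give 4,6-bis(benzyloxy)-2-hydroxy-3-(methoxyacetyl)benzaldehyde F2. NaBH4 at −20 °C should reduce the aldehyde in preference to the hindered, chelated ketone to give 1-[4,6-bis(benzyloxy)-2-hydroxy-3-(hydroxymethyl)phenyl]-2-methoxyethan-1-one F3. Benzoyl chloride in pyridine then acylates both hydroxyls, and the route is rejoined at 8.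

3. Step 4. The chelated phenol may react sluggishly, or aminomethylation may stray to C5 or to the ketone α-carbon. Fallback, constitution taken from symmetry: it sets out from 5, whose two free ring carbons are equivalent. Vilsmeier–Haack formylation (POCl3, DMF, EtOAc; aqueous hydrolysis) should give 2,4,6-trihydroxy-3-(methoxyacetyl)benzaldehyde F4. Benzylation of the two outer hydroxyls (BnBr, K2CO3, DMF) should leave free the hydroxyl between the two carbonyl groups and give F2, which is taken on through F3 as in the preceding fallback, and the route is rejoined at 8.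

**Further compounds**
F1 | step 6 | 1-[4,6-bis(benzyloxy)-3-{[2,4-dihydroxy-6-methoxy-5-methyl-3-(3-phenylpropanoyl)phenyl]methyl}-2-hydroxyphenyl]-2-methoxyethan-1-one | COCC(=O)c1c(O)c(Cc2c(O)c(C(=O)CCc3ccccc3)c(O)c(C)c2OC)c(OCc2ccccc2)cc1OCc1ccccc1
F2 | step 5 | 4,6-bis(benzyloxy)-2-hydroxy-3-(methoxyacetyl)benzaldehyde | COCC(=O)c1c(O)c(C=O)c(OCc2ccccc2)cc1OCc1ccccc1
F3 | step 5 | 1-[4,6-bis(benzyloxy)-2-hydroxy-3-(hydroxymethyl)phenyl]-2-methoxyethan-1-one | COCC(=O)c1c(O)c(CO)c(OCc2ccccc2)cc1OCc1ccccc1
F4 | step 4 | 2,4,6-trihydroxy-3-(methoxyacetyl)benzaldehyde | COCC(=O)c1c(O)cc(O)c(C=O)c1O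
A1 | direct plan | 5,7-bis(benzyloxy)-3-methoxyflavone | COc1c(-c2ccccc2)oc2cc(OCc3ccccc3)cc(OCc3ccccc3)c2c1=O
A2 | direct plan | 5,7-bis(benzyloxy)-8-[3-(benzyloxy)prop-2-yn-1-yl]-3-methoxyflavone | COc1c(-c2ccccc2)oc2c(CC#COCc3ccccc3)c(OCc3ccccc3)cc(OCc3ccccc3)c2c1=O
A3 | direct plan | 3-(benzyloxy)-2-{[5,7-bis(benzyloxy)-3-methoxyflavon-8-yl]methyl}cyclobut-2-en-1-one | COc1c(-c2ccccc2)oc2c(CC3=C(OCc4ccccc4)CC3=O)c(OCc3ccccc3)cc(OCc3ccccc3)c2c1=O
A4 | direct plan | 5,7-bis(benzyloxy)-8-{[6-(benzyloxy)-4-hydroxy-2-methoxy-3-methylphenyl]methyl}-3-methoxyflavone | COc1c(-c2ccccc2)oc2c(Cc3c(OCc4ccccc4)cc(O)c(C)c3OC)c(OCc3ccccc3)cc(OCc3ccccc3)c2c1=O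
A5 | direct plan | 5-(benzyloxy)-4-{[5,7-bis(benzyloxy)-3-methoxyflavon-8-yl]methyl}-3-methoxy-2-methylphenyl 3-phenylpropanoate | COc1c(-c2ccccc2)oc2c(Cc3c(OCc4ccccc4)cc(OC(=O)CCc4ccccc4)c(C)c3OC)c(OCc3ccccc3)cc(OCc3ccccc3)c2c1=O
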